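**Target:** 4-{[(2S)-3-hydroxy-1-(4-hydroxy-3,5-dimethoxyphenyl)-1-oxopropan-2-yl]oxy}-3-methoxybenzoic acid (compound 12). The configuration read from the SMILES is S.

## The problem

The target is a β-O-4 neolignan ketone with a three-carbon chain Cα(=O)–CβH(O–)–CγH2OH. Cα is bonded to C1 of ring A (the 4-hydroxy-3,5-dimethoxyphenyl ring), and Cβ is bonded through an ether oxygen to C4 of ring B (the 3-methoxybenzoic acid ring). Both rings are commercial arenes joined to the chain by one C–C and one C–O bond, so the skeleton is easy and the whole problem is the single stereocentre Cβ. Cβ–H lies between the Cα ketone and the aryloxy oxygen, so it is acidic and the centre racemises through the enol; the Cγ hydroxyl adds retro-aldol loss of formaldehyde and dehydration to the 2-aryloxy enone. No second stereocentre exists that could control or lock Cβ, so it must be set absolutely, and everything done after the Cα ketone is in place must be neutral, mild and short. The phenol of ring A and the carboxylic acid of ring B need masking groups that leave without base or strong acid. The feature that makes the key step possible is this same Cβ–H, flanked by the Cα carbonyl and carrying the O–C4 bond to ring B. When Cγ is carried as an ester, Cβ–H becomes a 1,3-dicarbonyl C–H, the enantiomers interconvert freely, and the Cα ketone is the handle by which a chiral reduction catalyst can select one of them.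

## Retrosynthesis

**12 ⇒ 11.** The two O–benzyl bonds are cut (benzyl ether on ring A, benzyl ester on ring B). A benzyl ester is preferred to a methyl ester because saponification would destroy Cβ, whereas hydrogenolysis is neutral and frees both groups at once. The forward step must cleave two benzylic C–O bonds faster than it touches the aryl ketone or the Cβ–O bond.

**11 ⇒ 10.** The Cα ketone is traced back to a Cα carbinol, diol 10. This keeps Cβ out of the α-keto position in every earlier step. Because Cα is erased again, only the configuration at Cβ matters in 10. The forward step needs an oxidant that takes the benzylic secondary alcohol, leaves the primary Cγ alcohol and is not basic.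

**10 ⇒ 9.** The Cγ alcohol is traced back to a methyl ester, hydroxy ester 9. The ester is what makes Cβ–H exchangeable in the key step. The forward reduction must distinguish the activated aliphatic ester from the benzoate of ring B.

**9 ⇒ 7 (key).** The Cα–H bond is removed to give the racemic α-aryloxy β-keto ester 7. Compound 9 has two defined stereocentres and 7 has no stereochemical information at all. Against the neighbouring cuts (Cα–Cβ aldol, Cβ–Cγ hydroxymethylation), this one turns the lability of Cβ into the source of stereoconvergence. The forward reaction is a catalytic asymmetric transfer hydrogenation under dynamic kinetic resolution, which must funnel both enantiomers of 7 into one diastereomer of 9.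

**7 ⇒ 4 + 6.** The Cβ–O bond is cut to chloro keto ester 4 and phenol 6. Since Cβ racemises in 7 anyway, this bond can be made by the simplest substitution with no stereocontrol. The forward step is a phenoxide displacement on an α-halo-1,3-dicarbonyl compound.

**4 ⇒ 3 ⇒ 2 ⇒ 1 and 6 ⇒ 5.** The Cβ–Cl bond, the Cβ–Cγ bond (Claisen C-acylation of the methyl ketone 2 with a carbonate diester) and the benzyl ether are removed in turn, reaching acetosyringone 1. Phenol 6 is the benzyl ester of vanillic acid 5. Every step in this run-up is a standard enolate or alkylation reaction.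

## Roads not taken

Alternative 1: This is the most obvious cut, Cα–Cβ, as an auxiliary-controlled aldol. The boron Z-enolate of the aryloxyacetyl oxazolidinone A1 would add to aldehyde A2 to give the syn adduct A3, and reductive removal of the auxiliary would meet the route at 10. It is sound and of similar length, and it is kept as the fallback for the key step. The chosen plan is preferred because it needs no stoichiometric auxiliary or low-temperature enolate chemistry, and it draws the configuration from a small amount of catalyst acting on a precursor made without stereocontrol.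

Alternative 2: The Cβ–Cγ cut is the aldol addition of the 2-aryloxy ketone A4 to formaldehyde A5, the usual way to racemic ketones of this type. An enantioselective version would give 11 directly and save steps. The product, however, would form under the same enolising conditions that racemise it and reverse it by retro-aldol. Its only stereocentre is the labile one, so no diastereomer can be purified, and an enantioselective formaldehyde aldol on an α-aryloxy aryl ketone lacks close precedent. In the chosen plan Cβ is set in the same step that removes it from the α-keto position, and any stereochemical error is removable as a diastereomer.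

Alternative 3: The Cβ–O cut with a chiral-pool carbon would use Mitsunobu inversion of the (R)-glycerate A6 by phenol 6 to give A7. Conversion to the Weinreb amide A8 and addition of the aryllithium A9 would form the Cα–ring A bond, and hydrogenolysis would give 12. The aryllithium would meet the ring B ester. The Cβ–H of A8, α to the amide and β to a benzyloxy group, would be exposed to a strong base and could racemise or eliminate. The configuration would be set early and carried through the harshest step, and the sequence would be longer.

Key step: step 6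

Assumption: the syn preference known for ruthenium–TsDPEN transfer hydrogenation of α-alkoxy aryl β-keto esters is taken to hold for the α-aryloxy ester 7; if the opposite relative configuration were favoured, the enantiomeric catalyst would be used, since only Cβ is kept.

In the propanoate names of 3, 4, 7 and 9, Cβ is C2 and Cα is C3.

## Route

Step 1
Reactants: 1 acetosyringone, 1-(4-hydroxy-3,5-dimethoxyphenyl)ethan-1-one
Product: 2 1-[4-(benzyloxy)-3,5-dimethoxyphenyl]ethan-1-one
Conditions: BnBr (1.1 equiv), K2CO3 (1.5 equiv), DMF, 60 °C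
Reagents that add atoms: benzyl bromide, BrCc1ccccc1
Why: Williamson ether synthesis on the phenoxide; the benzyl ether keeps the phenol out of the enolate chemistry of steps 2 to 5 and leaves by hydrogenolysis at the end.

Step 2
Reactants: 2 1-[4-(benzyloxy)-3,5-dimethoxyphenyl]ethan-1-one
Product: 3 methyl 3-[4-(benzyloxy)-3,5-dimethoxyphenyl]-3-oxopropanoate
Conditions: NaH (2.5 equiv), dimethyl carbonate (3 equiv), THF, reflux; then 1 M HCl, 0 °C
Reagents that add atoms: dimethyl carbonate, COC(=O)OC
Why: Crossed Claisen condensation of the methyl ketone enolate with a non-enolisable carbonate, driven by deprotonation of the β-keto ester formed; it brings in Cγ at the ester oxidation level that the key step needs.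

Step 3
Reactants: 3 methyl 3-[4-(benzyloxy)-3,5-dimethoxyphenyl]-3-oxopropanoate
Product: 4 methyl 3-[4-(benzyloxy)-3,5-dimethoxyphenyl]-2-chloro-3-oxopropanoate (racemic)
Conditions: SO2Cl2 (1.05 equiv), CH2Cl2, 0 °C to rt
Reagents that add atoms: sulfuryl chloride, O=S(=O)(Cl)Cl
Why: Electrophilic α-chlorination of the enol of a β-keto ester; the enol is far more nucleophilic than ring A, whose free positions are flanked and deactivated by the acyl group, and one equivalent limits dichlorination.

Step 4
Reactants: 5 vanillic acid, 4-hydroxy-3-methoxybenzoic acid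
Product: 6 benzyl 4-hydroxy-3-methoxybenzoate
Conditions: BnBr (1.05 equiv), KHCO3 (1.2 equiv), DMF, 40 °C
Reagents that add atoms: benzyl bromide, BrCc1ccccc1
Why: O-alkylation of the carboxylate; hydrogencarbonate ionises the acid but not the phenol, so the ester forms selectively and the phenol stays free for step 5.

Step 5
Reactants: 4 methyl 3-[4-(benzyloxy)-3,5-dimethoxyphenyl]-2-chloro-3-oxopropanoate; 6 benzyl 4-hydroxy-3-methoxybenzoate
Product: 7 methyl 3-[4-(benzyloxy)-3,5-dimethoxyphenyl]-2-{4-[(benzyloxy)carbonyl]-2-methoxyphenoxy}-3-oxopropanoate (racemic)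
Conditions: K2CO3 (1.5 equiv), acetone, 50 °C; aq NH4Cl work-up
Reagents that add atoms: none
Why: SN2 displacement of the activated α-chloride by the phenoxide (Williamson ether synthesis), a standard entry to 2-aryloxy-1,3-dicarbonyl compounds; the Cβ–O bond is made without stereocontrol because Cβ racemises in 7 anyway.

Step 6
Reactants: 7 methyl 3-[4-(benzyloxy)-3,5-dimethoxyphenyl]-2-{4-[(benzyloxy)carbonyl]-2-methoxyphenoxy}-3-oxopropanoate (racemic)
Product: 9 methyl (2R,3S)-3-[4-(benzyloxy)-3,5-dimethoxyphenyl]-2-{4-[(benzyloxy)carbonyl]-2-methoxyphenoxy}-3-hydroxypropanoate, via achiral enol tautomer 8 (not isolated)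
Conditions: RuCl[(R,R)-TsDPEN](p-cymene) (2 mol %), HCO2H/Et3N (5:2), CH2Cl2, 30 °C; chromatography or crystallisation to remove the minor diastereomer
Reagents that add atoms: none
Why: This is an asymmetric transfer hydrogenation with dynamic kinetic resolution, the reaction type established for racemic α-alkoxy aryl β-keto esters. The chloride complex gives the 18-electron ruthenium hydride, which passes hydride from ruthenium and a proton from the ligand N–H to the Cα ketone through a six-membered outer-sphere transition state (Noyori–Ikariya mechanism); no ring is closed. The enantiomers of 7 interconvert through the achiral enol 8, because Cβ–H lies between the ketone and the ester and carries the aryloxy oxygen, and this exchange is expected to be faster than reduction of either enantiomer. The configuration at Cα is set by the catalyst: the CH/π contact between the η6-arene and ring A places the aryl group as in acetophenone reductions, which with the (R,R)-ligand should give the (3S) carbinol. The configuration at Cβ is set by the substrate within that transition state: only (R)-7 can take the hydride on the catalyst-preferred face anti to the Cβ–O bond with the ester beside the carbonyl oxygen (polar Felkin–Anh arrangement), so it should be reduced faster and give the syn (2R,3S) product while (S)-7 is returned through 8. The selectivity needed is syn over anti, since after step 8 the anti isomer would become the enantiomer of the target; the electronegative, bulky aryloxy group is what secures it, and the minor isomer is removed as a diastereomer at this stage. The benzyl ether and the three ester groups are inert to the ruthenium hydride.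

Step 7
Reactants: 9 methyl (2R,3S)-3-[4-(benzyloxy)-3,5-dimethoxyphenyl]-2-{4-[(benzyloxy)carbonyl]-2-methoxyphenoxy}-3-hydroxypropanoate
Product: 10 benzyl 4-{[(1S,2S)-1-[4-(benzyloxy)-3,5-dimethoxyphenyl]-1,3-dihydroxypropan-2-yl]oxy}-3-methoxybenzoate
Conditions: NaBH4 (6 equiv), THF/H2O (3:1), 0 °C to rt
Reagents that add atoms: none
Why: Borohydride reduction of an ester activated by the α-aryloxy group and the neighbouring hydroxyl, the usual way from such hydroxy esters to 1,3-diols; the conjugated benzyl benzoate of ring B should not be reduced at room temperature, and the absence of an alcohol co-solvent avoids transesterification. Cβ is untouched; its descriptor changes from R to S only because CH2OH ranks below the Cα carbon where CO2Me ranked above it.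

Step 8
Reactants: 10 benzyl 4-{[(1S,2S)-1-[4-(benzyloxy)-3,5-dimethoxyphenyl]-1,3-dihydroxypropan-2-yl]oxy}-3-methoxybenzoate
Product: 11 benzyl 4-{[(2S)-1-[4-(benzyloxy)-3,5-dimethoxyphenyl]-3-hydroxy-1-oxopropan-2-yl]oxy}-3-methoxybenzoate
Conditions: DDQ (1.5 equiv), 1,4-dioxane, rt, dark; cold aq NaHCO3 wash
Reagents that add atoms: none
Why: Hydride abstraction by DDQ from the electron-rich benzylic Cα–H gives the protonated ketone directly, a selective benzylic alcohol oxidation known for 1-aryl-2-aryloxypropane-1,3-diols; the primary Cγ alcohol is not benzylic and should be left. The medium is not basic, so Cβ–H should not exchange, and the Cα stereocentre, having served as relay, is erased here.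

Step 9
Reactants: 11 benzyl 4-{[(2S)-1-[4-(benzyloxy)-3,5-dimethoxyphenyl]-3-hydroxy-1-oxopropan-2-yl]oxy}-3-methoxybenzoate
Product: 12 4-{[(2S)-3-hydroxy-1-(4-hydroxy-3,5-dimethoxyphenyl)-1-oxopropan-2-yl]oxy}-3-methoxybenzoic acid
Conditions: H2 (1 atm), Pd/C (10 wt % Pd), EtOAc, rt; filtration through Celite
Reagents that add atoms: none
Why: Heterogeneous hydrogenolysis of the benzyl ether and the benzyl ester in one neutral operation; in ethyl acetate at one atmosphere the electron-rich aryl ketone and the Cβ–O bond are expected to react much more slowly than the two O-benzyl groups, and no acid or base touches Cβ.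

## Compound list

1 | acetosyringone, 1-(4-hydroxy-3,5-dimethoxyphenyl)ethan-1-one | CC(=O)c1cc(OC)c(O)c(OC)c1 | starting material
2 | 1-[4-(benzyloxy)-3,5-dimethoxyphenyl]ethan-1-one | CC(=O)c1cc(OC)c(OCc2ccccc2)c(OC)c1 | intermediate
3 | methyl 3-[4-(benzyloxy)-3,5-dimethoxyphenyl]-3-oxopropanoate | COC(=O)CC(=O)c1cc(OC)c(OCc2ccccc2)c(OC)c1 | intermediate
4 | methyl 3-[4-(benzyloxy)-3,5-dimethoxyphenyl]-2-chloro-3-oxopropanoate (racemic) | COC(=O)C(Cl)C(=O)c1cc(OC)c(OCc2ccccc2)c(OC)c1 | intermediate
5 | vanillic acid, 4-hydroxy-3-methoxybenzoic acid | COc1cc(C(=O)O)ccc1O | starting material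
6 | benzyl 4-hydroxy-3-methoxybenzoate | COc1cc(C(=O)OCc2ccccc2)ccc1O | intermediate
7 | methyl 3-[4-(benzyloxy)-3,5-dimethoxyphenyl]-2-{4-[(benzyloxy)carbonyl]-2-methoxyphenoxy}-3-oxopropanoate (racemic) | COc1cc(C(=O)OCc2ccccc2)ccc1OC(C(=O)OC)C(=O)c1cc(OC)c(OCc2ccccc2)c(OC)c1 | intermediate
8 | achiral enol tautomer of 7, methyl (E)-3-[4-(benzyloxy)-3,5-dimethoxyphenyl]-2-{4-[(benzyloxy)carbonyl]-2-methoxyphenoxy}-3-hydroxyprop-2-enoate | O/C(c1cc(OC)c(OCc2ccccc2)c(OC)c1)=C(/Oc1ccc(C(=O)OCc2ccccc2)cc1OC)C(=O)OC | intermediate (not isolated)
9 | methyl (2R,3S)-3-[4-(benzyloxy)-3,5-dimethoxyphenyl]-2-{4-[(benzyloxy)carbonyl]-2-methoxyphenoxy}-3-hydroxypropanoate | COc1cc(C(=O)OCc2ccccc2)ccc1O[C@@H](C(=O)OC)[C@@H](O)c1cc(OC)c(OCc2ccccc2)c(OC)c1 | intermediate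
10 | benzyl 4-{[(1S,2S)-1-[4-(benzyloxy)-3,5-dimethoxyphenyl]-1,3-dihydroxypropan-2-yl]oxy}-3-methoxybenzoate | COc1cc(C(=O)OCc2ccccc2)ccc1O[C@@H](CO)[C@@H](O)c1cc(OC)c(OCc2ccccc2)c(OC)c1 | intermediate
11 | benzyl 4-{[(2S)-1-[4-(benzyloxy)-3,5-dimethoxyphenyl]-3-hydroxy-1-oxopropan-2-yl]oxy}-3-methoxybenzoate | COc1cc(C(=O)OCc2ccccc2)ccc1O[C@@H](CO)C(=O)c1cc(OC)c(OCc2ccccc2)c(OC)c1 | intermediate
12 | 4-{[(2S)-3-hydroxy-1-(4-hydroxy-3,5-dimethoxyphenyl)-1-oxopropan-2-yl]oxy}-3-methoxybenzoic acid | COc1cc(C(=O)O)ccc1O[C@@H](CO)C(=O)c1cc(OC)c(O)c(OC)c1 | target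

## Step count and least certain steps

Total steps: 9. Longest linear sequence: 8 (steps 1, 2, 3, 5, 6, 7, 8, 9); step 4 is a one-step side branch.

**Step 6 (key step).** The most likely failure is insufficient kinetic discrimination between the two enantiomers of 7 in the hydride transfer, which after step 8 would appear as loss of enantiomeric purity. Slow turnover is also possible. The reason is that the aryloxy group is larger and less basic than the alkoxy groups for which the syn preference is established, and the keto ester is electron-rich and strongly enolised. The fallback is an auxiliary-controlled aldol that sets out from 6 and returns at 10. Phenol 6 is O-alkylated with the known reagent (4R)-4-benzyl-3-(bromoacetyl)-1,3-oxazolidin-2-one (K2CO3, acetone) to give (4R)-4-benzyl-3-({4-[(benzyloxy)carbonyl]-2-methoxyphenoxy}acetyl)-1,3-oxazolidin-2-one F1, the compound called A1 above. Its dibutylboron Z-enolate (Bu2BOTf, iPr2NEt, CH2Cl2, −78 °C) adds to purchased 4-(benzyloxy)-3,5-dimethoxybenzaldehyde F2 to give the syn aldol adduct (4R)-4-benzyl-3-[(2R,3S)-3-[4-(benzyloxy)-3,5-dimethoxyphenyl]-2-{4-[(benzyloxy)carbonyl]-2-methoxyphenoxy}-3-hydroxypropanoyl]-1,3-oxazolidin-2-one F3. NaBH4 in THF/H2O then removes the auxiliary reductively and gives 10.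

**Step 5.** The phenoxide may attack chlorine (dehalogenation back to 3), or 4 may be deprotonated to an unreactive chloro enolate, because 4 is both a carbon acid and a source of positive halogen. The fallback replaces substitution by carbene O–H insertion; it sets out from 3 and returns at 7. Diazo transfer to 3 (4-acetamidobenzenesulfonyl azide, Et3N, MeCN) gives methyl 3-[4-(benzyloxy)-3,5-dimethoxyphenyl]-2-diazo-3-oxopropanoate F4. Rh2(OAc)4 (1 mol %) in CH2Cl2 at reflux with 6 then inserts the rhodium carbene into the phenol O–H bond to give 7.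

**Step 8.** Hydride abstraction may be slow, because the 4-benzyloxy group of ring A is twisted out of conjugation by the two flanking methoxy groups. If the reaction has to be prolonged, the acidic hydroquinone by-product may enolise the new ketone. The fallback is a protect, oxidise, release sequence from 10 to 11. TBSCl and imidazole (CH2Cl2, 0 °C) silylate the primary Cγ hydroxyl to give benzyl 4-{[(1S,2S)-1-[4-(benzyloxy)-3,5-dimethoxyphenyl]-3-{[tert-butyl(dimethyl)silyl]oxy}-1-hydroxypropan-2-yl]oxy}-3-methoxybenzoate F5. Dess–Martin periodinane buffered with NaHCO3 (CH2Cl2, 0 °C) oxidises the benzylic alcohol to benzyl 4-{[(2S)-1-[4-(benzyloxy)-3,5-dimethoxyphenyl]-3-{[tert-butyl(dimethyl)silyl]oxy}-1-oxopropan-2-yl]oxy}-3-methoxybenzoate F6. HF·pyridine in THF at 0 °C removes the silyl group under acidic conditions and gives 11.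

**Step 9.** Over-reduction on palladium may compete with debenzylation: hydrogenation of the aryl ketone, or hydrogenolysis of the Cβ–O bond that is activated by the neighbouring carbonyl. The fallback reverses the order of the last two operations, from 10 to 12. Hydrogenolysis of 10 (H2, Pd/C, EtOAc/MeOH), which holds no ketone, gives 4-{[(1S,2S)-1,3-dihydroxy-1-(4-hydroxy-3,5-dimethoxyphenyl)propan-2-yl]oxy}-3-methoxybenzoic acid F7. DDQ (1.05 equiv, dioxane, rt) then oxidises only the 4-hydroxybenzylic Cα carbinol, a much faster oxidation than that of step 8, to give 12, which is purified by reverse-phase chromatography.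

## Further compounds

F1 | step 6 | (4R)-4-benzyl-3-({4-[(benzyloxy)carbonyl]-2-methoxyphenoxy}acetyl)-1,3-oxazolidin-2-one | O=C1OC[C@@H](Cc2ccccc2)N1C(=O)COc1ccc(C(=O)OCc2ccccc2)cc1OC
F2 | step 6 | 4-(benzyloxy)-3,5-dimethoxybenzaldehyde | O=Cc1cc(OC)c(OCc2ccccc2)c(OC)c1
F3 | step 6 | (4R)-4-benzyl-3-[(2R,3S)-3-[4-(benzyloxy)-3,5-dimethoxyphenyl]-2-{4-[(benzyloxy)carbonyl]-2-methoxyphenoxy}-3-hydroxypropanoyl]-1,3-oxazolidin-2-one | COc1cc(C(=O)OCc2ccccc2)ccc1O[C@@H](C(=O)N1[C@H](Cc2ccccc2)COC1=O)[C@@H](O)c1cc(OC)c(OCc2ccccc2)c(OC)c1
F4 | step 5 | methyl 3-[4-(benzyloxy)-3,5-dimethoxyphenyl]-2-diazo-3-oxopropanoate | COC(=O)C(=[N+]=[N-])C(=O)c1cc(OC)c(OCc2ccccc2)c(OC)c1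
F5 | step 8 | benzyl 4-{[(1S,2S)-1-[4-(benzyloxy)-3,5-dimethoxyphenyl]-3-{[tert-butyl(dimethyl)silyl]oxy}-1-hydroxypropan-2-yl]oxy}-3-methoxybenzoate | COc1cc(C(=O)OCc2ccccc2)ccc1O[C@@H](CO[Si](C)(C)C(C)(C)C)[C@@H](O)c1cc(OC)c(OCc2ccccc2)c(OC)c1
F6 | step 8 | benzyl 4-{[(2S)-1-[4-(benzyloxy)-3,5-dimethoxyphenyl]-3-{[tert-butyl(dimethyl)silyl]oxy}-1-oxopropan-2-yl]oxy}-3-methoxybenzoate | COc1cc(C(=O)OCc2ccccc2)ccc1O[C@@H](CO[Si](C)(C)C(C)(C)C)C(=O)c1cc(OC)c(OCc2ccccc2)c(OC)c1
F7 | step 9 | 4-{[(1S,2S)-1,3-dihydroxy-1-(4-hydroxy-3,5-dimethoxyphenyl)propan-2-yl]oxy}-3-methoxybenzoic acid | COc1cc(C(=O)O)ccc1O[C@@H](CO)[C@@H](O)c1cc(OC)c(O)c(OC)c1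
A1 | alternative 1 | (4R)-4-benzyl-3-({4-[(benzyloxy)carbonyl]-2-methoxyphenoxy}acetyl)-1,3-oxazolidin-2-one | O=C1OC[C@@H](Cc2ccccc2)N1C(=O)COc1ccc(C(=O)OCc2ccccc2)cc1OC
A2 | alternative 1 | 4-(benzyloxy)-3,5-dimethoxybenzaldehyde | O=Cc1cc(OC)c(OCc2ccccc2)c(OC)c1
A3 | alternative 1 | (4R)-4-benzyl-3-[(2R,3S)-3-[4-(benzyloxy)-3,5-dimethoxyphenyl]-2-{4-[(benzyloxy)carbonyl]-2-methoxyphenoxy}-3-hydroxypropanoyl]-1,3-oxazolidin-2-one | COc1cc(C(=O)OCc2ccccc2)ccc1O[C@@H](C(=O)N1[C@H](Cc2ccccc2)COC1=O)[C@@H](O)c1cc(OC)c(OCc2ccccc2)c(OC)c1
A4 | alternative 2 | benzyl 4-{2-[4-(benzyloxy)-3,5-dimethoxyphenyl]-2-oxoethoxy}-3-methoxybenzoate | COc1cc(C(=O)OCc2ccccc2)ccc1OCC(=O)c1cc(OC)c(OCc2ccccc2)c(OC)c1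
A5 | alternative 2 | formaldehyde | C=O
A6 | alternative 3 | methyl (2R)-3-(benzyloxy)-2-hydroxypropanoate | COC(=O)[C@H](O)COCc1ccccc1
A7 | alternative 3 | methyl (2S)-3-(benzyloxy)-2-{4-[(benzyloxy)carbonyl]-2-methoxyphenoxy}propanoate | COc1cc(C(=O)OCc2ccccc2)ccc1O[C@@H](COCc1ccccc1)C(=O)OC
A8 | alternative 3 | benzyl 4-{[(2S)-3-(benzyloxy)-1-[methoxy(methyl)amino]-1-oxopropan-2-yl]oxy}-3-methoxybenzoate | COc1cc(C(=O)OCc2ccccc2)ccc1O[C@@H](COCc1ccccc1)C(=O)N(C)OC
A9 | alternative 3 | [4-(benzyloxy)-3,5-dimethoxyphenyl]lithium | [Li]c1cc(OC)c(OCc2ccccc2)c(OC)c1
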